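**Plan**
Target numbering, used in all explanations: seven-membered ring C1(Me)=C2–C3–C4(Me)–C8(H)–C9(OAr)–C10, five-membered ring C4–C5(OH)–C6–C7(OH)(iPr)–C8. The enabling feature is that the fully substituted carbinol carbon C7 lies five atoms from the ring-fusion carbon C8 (C8–C4–C5–C6–C7) and C8 is bonded to the oxygen-bearing C9, so a carbenoid at C8 beside a C9 ketone can insert into the oxygen-activated C7–H bond of an open chain carried by C4.
Retrosynthetic cuts, in order: C9–O ester; C7–C8 (C–H insertion, opens the five-membered ring); C5–C6 (aldol) together with the C7 carbinol; C4–C5 (conjugate alkenylation of a symmetric dienone); seven-membered ring back to a furan/oxyallyl (4+3) adduct.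
Forward: the seven-membered ring is made first, the C5–C7 chain is grown on C4, the five-membered ring closes by insertion, then alkene shift, C9 reduction and acylation.
Stereochemistry: C4 from a catalytic asymmetric conjugate addition; C5 from a reagent-controlled boron aldol; C7 from a hydroxyl-directed 1,3-anti reduction, carried through the insertion with retention; C8 by equilibration to the trans ring fusion; C9 by hydride delivery from the C7 hydroxyl.

Key step: step 11

Assumption: (−)-Ipc2BCl is taken to send methyl ketone enolates to the Re face of aldehydes, and the (S,S)-phosphinamine–copper catalyst to give the (R)-adduct; both chiral reagents exist in either enantiomeric form, so a reversed sense would be met with the antipode.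

**Step 1**
Reactants: 1 2,5-dimethylfuran; 2 1,3-dichloropropan-2-one
Product: 3 2-chloro-1,5-dimethyl-8-oxabicyclo[3.2.1]oct-6-en-3-one (racemic; both C2 epimers)
Conditions: Et3N, CF3CH2OH, 0 °C → rt (1 in excess)
Reagents that add atoms: none
Why: Dehydrochlorination of the α-chloro ketone in the ionising, weakly nucleophilic fluoro alcohol generates a chloro-substituted oxyallyl cation that the electron-rich furan traps in a (4+3) cycloaddition; the bridgehead methyl groups are necessarily cis and the chlorine-bearing centre is removed in step 2.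

**Step 2**
Reactants: 3 2-chloro-1,5-dimethyl-8-oxabicyclo[3.2.1]oct-6-en-3-one
Product: 5 (1R,5S)-1,5-dimethyl-8-oxabicyclo[3.2.1]octan-3-one (meso), via saturated chloro ketone 4 (not isolated)
Conditions: H2 (1 atm), Pd/C, Et3N, EtOAc, rt
Reagents that add atoms: none
Why: Catalytic hydrogenation saturates the strained ring alkene and, with base present, hydrogenolyses the carbonyl-activated C–Cl bond, so one operation should give the achiral meso ketone.

**Step 3**
Reactants: 5 (1R,5S)-1,5-dimethyl-8-oxabicyclo[3.2.1]octan-3-one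
Product: 7 3,6-dimethylcyclohepta-2,6-dien-1-one, via hydroxy enone 6 (not isolated)
Conditions: TsOH·H2O (cat.), toluene, reflux, Dean–Stark
Reagents that add atoms: none
Why: Acid-catalysed β-elimination (retro-oxa-Michael) of the tertiary β-alkoxy ketone opens the ether bridge and dehydration of the tertiary β-hydroxy ketone so formed gives the cross-conjugated dienone, the established conversion of 8-oxabicyclo[3.2.1]octan-3-ones into 4,5-dihydrotropones, eased here by the tertiary C–O bonds.

**Step 4**
Reactants: 7 3,6-dimethylcyclohepta-2,6-dien-1-one; 8 hex-1-yne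
Product: 10 (6R)-6-[(1E)-hex-1-en-1-yl]-3,6-dimethylcyclohept-2-en-1-one, via alkenylalane 9 (not isolated)
Conditions: 8, iBu2AlH, hexane, 50 °C; then 7, Cu(O2CC4H3S) (10 mol %, monovalent copper), SimplePhos ligand Ph2P–N[(S)-CH(CH3)Ph]2 (11 mol %), Et2O, −30 °C
Reagents that add atoms: none
Why: syn-Hydroalumination of the terminal alkyne gives the (E)-alkenylalane, which undergoes copper-catalysed asymmetric conjugate addition to one of the two homotopic β-methyl enone units of the symmetric dienone; the chiral phosphinamine–copper complex selects the face and so sets the quaternary carbon C4 as R, while the aluminium enolate formed prevents a second addition.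

**Step 5**
Reactants: 10 (6R)-6-[(1E)-hex-1-en-1-yl]-3,6-dimethylcyclohept-2-en-1-one
Product: 12 (1R)-1,5-dimethyl-3-oxocyclohept-4-ene-1-carbaldehyde, via secondary ozonide 11 (not isolated)
Conditions: O3, CH2Cl2, −78 °C (Sudan Red 7B end point); then PPh3, −78 °C → rt
Reagents that add atoms: ozone, [O-][O+]=O
Why: Ozonolysis with reductive work-up cleaves the electron-rich 1,2-disubstituted alkene much faster than the carbonyl-conjugated ring alkene, and the aldehyde obtained (C5) has no α-hydrogen, so the quaternary stereocentre cannot be lost.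

**Step 6**
Reactants: 12 (1R)-1,5-dimethyl-3-oxocyclohept-4-ene-1-carbaldehyde; 13 3-methylbutan-2-one
Product: 16 (6R)-6-[(1R)-1-hydroxy-4-methyl-3-oxopentyl]-3,6-dimethylcyclohept-2-en-1-one, via boron enolate 14 (not isolated), via boron aldolate 15 (not isolated)
Conditions: 13, (−)-Ipc2BCl, Et3N, Et2O, 0 °C; then 12, −78 → −20 °C; then H2O2, MeOH, pH 7 buffer, 0 °C
Reagents that add atoms: none
Why: Boron aldol reaction in which the kinetically formed diisopinocampheylboron enolate of the methyl ketone adds to the aldehyde, the only sufficiently electrophilic carbonyl group, through a cyclic transition state whose isopinocampheyl ligands direct attack to the Re face, setting C5 as R under reagent control because the α-quaternary aldehyde has no useful facial bias of its own.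

**Step 7**
Reactants: 16 (6R)-6-[(1R)-1-hydroxy-4-methyl-3-oxopentyl]-3,6-dimethylcyclohept-2-en-1-one
Product: 17 (6R)-6-[(1R,3R)-1,3-dihydroxy-4-methylpentyl]-3,6-dimethylcyclohept-2-en-1-one
Conditions: Me4NBH(OAc)3, MeCN/AcOH (1:1), −30 °C
Reagents that add atoms: none
Why: Evans–Saksena reduction in which the C5 hydroxyl exchanges onto boron and the alkoxyborohydride delivers hydride intramolecularly through a chair transition state, giving the 1,3-anti diol with C7 as R, while the ring enone, which has no β-hydroxyl, is left alone.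

**Step 8**
Reactants: 17 (6R)-6-[(1R,3R)-1,3-dihydroxy-4-methylpentyl]-3,6-dimethylcyclohept-2-en-1-one
Product: 18 (6R)-6-[(1R,3R)-1-hydroxy-4-methyl-3-(triethylsilyloxy)pentyl]-3,6-dimethylcyclohept-2-en-1-one
Conditions: Et3SiCl (1.05 equiv), imidazole, CH2Cl2, −40 °C
Reagents that add atoms: chlorotriethylsilane, CC[Si](Cl)(CC)CC
Why: Kinetic silylation distinguishes the two secondary hydroxyls, the C7 carbinol beside the isopropyl group reacting faster than the neopentylic C5 carbinol beside the quaternary carbon; no stereocentre is formed.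

**Step 9**
Reactants: 18 (6R)-6-[(1R,3R)-1-hydroxy-4-methyl-3-(triethylsilyloxy)pentyl]-3,6-dimethylcyclohept-2-en-1-one
Product: 19 (6R)-6-[(1R,3R)-1-(tert-butyldimethylsilyloxy)-4-methyl-3-(triethylsilyloxy)pentyl]-3,6-dimethylcyclohept-2-en-1-one
Conditions: tBuMe2SiOTf, 2,6-lutidine, CH2Cl2, −78 → 0 °C
Reagents that add atoms: tert-butyldimethylsilyl trifluoromethanesulfonate, CC(C)(C)[Si](C)(C)OS(=O)(=O)C(F)(F)F
Why: The reactive silyl triflate with a hindered pyridine base silylates the remaining hindered C5 hydroxyl without enolising the enone or disturbing the triethylsilyl ether, giving two silyl ethers of different lability.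

**Step 10**
Reactants: 19 (6R)-6-[(1R,3R)-1-(tert-butyldimethylsilyloxy)-4-methyl-3-(triethylsilyloxy)pentyl]-3,6-dimethylcyclohept-2-en-1-one
Product: 22 (3R)-3-[(1R,3R)-1-(tert-butyldimethylsilyloxy)-4-methyl-3-(triethylsilyloxy)pentyl]-2-diazo-3,6-dimethylcyclohept-6-en-1-one, via lithium enolate 20 (not isolated), via trifluoroacetyl ketone 21 (not isolated)
Conditions: LiN(SiMe3)2, THF, −78 °C; CF3CO2CH2CF3, −78 °C; then 4-acetamidobenzenesulfonyl azide, Et3N, H2O, MeCN, rt
Reagents that add atoms: 4-acetamidobenzenesulfonyl azide, CC(=O)Nc1ccc(cc1)S(=O)(=O)N=[N+]=[N-]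
Why: Regitz diazo transfer in its detrifluoroacetylative form, in which kinetic deprotonation of the enone can only occur at the α′ methylene C8 (C10 is an sp2 carbon), C-trifluoroacetylation activates that position for diazo transfer and loss of the trifluoroacetyl group leaves the α′-diazo enone with all stereocentres untouched.

**Step 11**
Reactants: 22 (3R)-3-[(1R,3R)-1-(tert-butyldimethylsilyloxy)-4-methyl-3-(triethylsilyloxy)pentyl]-2-diazo-3,6-dimethylcyclohept-6-en-1-one
Product: 24 (1R,3R,3aR,8aR)-1-(tert-butyldimethylsilyloxy)-6,8a-dimethyl-3-(propan-2-yl)-3-(triethylsilyloxy)-2,3,3a,7,8,8a-hexahydroazulen-4(1H)-one (trans-fused), via cis-fused ketone 23 (not isolated)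
Conditions: Rh2(OAc)4 (1 mol %, divalent rhodium), CH2Cl2, rt, slow addition of 22; then concentration, DBU (0.3 equiv), toluene, rt
Reagents that add atoms: none
Why: Rh2(OAc)4 takes N2 from 22 to give an electrophilic carbenoid at C8 that cannot collapse by 1,2-hydride shift (C4 is quaternary, C9 is a carbonyl) and inserts into the C7–H bond through a concerted three-centre transition state, the known rhodium-catalysed intramolecular C–H insertion of α-diazo ketones into ether-activated C–H bonds. The cyclopentane C4–C5–C6–C7–C8 closes in the 1,5 mode, the carbenoid carbon bonding to the fifth atom of the chain C8–C4–C5–C6–C7. C7 is controlled by the open-chain stereocentre, because insertion proceeds with retention and the (R) silyloxy methine becomes the (R) tertiary carbinol carbon. C8 is controlled in two stages: the tether on C4 can reach only the carbenoid lobe on its own side, which should give the cis-fused ketone 23, and DBU then equilibrates this α-carbonyl methine to the trans-fused 24, expected to be the more stable epimer because the ring carbonyl carbon on C8 then lies away from the isopropyl group on C7. The step needs site selectivity for C7–H and no ylide formation: C7–H is the only tertiary, oxygen-activated C–H in a 1,5 relationship (C5–H and C6–H2 would give three- and four-membered rings, the isopropyl methine a six-membered one), and the bulky, weakly basic silyl ethers together with slow addition to dilute catalyst hold back oxonium ylide formation and carbene dimerisation.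

**Step 12**
Reactants: 24 (1R,3R,3aR,8aR)-1-(tert-butyldimethylsilyloxy)-6,8a-dimethyl-3-(propan-2-yl)-3-(triethylsilyloxy)-2,3,3a,7,8,8a-hexahydroazulen-4(1H)-one
Product: 26 (1R,3R,3aR,8aR)-1-(tert-butyldimethylsilyloxy)-6,8a-dimethyl-3-(propan-2-yl)-3-(triethylsilyloxy)-1,2,3,3a,8,8a-hexahydroazulen-4(5H)-one, via potassium dienolate 25 (not isolated)
Conditions: KN(SiMe3)2, THF, −78 °C; then inverse quench into AcOH/THF, −78 °C
Reagents that add atoms: none
Why: Deconjugation by kinetic α-protonation of an extended dienolate, in which the base removes a γ-proton at C2 (the C8 methine is shielded by its two fully substituted neighbours) and acetic acid protonates the dienolate at C10 faster than at C2, moving the alkene to C1=C2 without touching C4, C5, C7 or C8.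

**Step 13**
Reactants: 26 (1R,3R,3aR,8aR)-1-(tert-butyldimethylsilyloxy)-6,8a-dimethyl-3-(propan-2-yl)-3-(triethylsilyloxy)-1,2,3,3a,8,8a-hexahydroazulen-4(5H)-one
Product: 27 (1R,3R,3aR,8aR)-1-(tert-butyldimethylsilyloxy)-3-hydroxy-6,8a-dimethyl-3-(propan-2-yl)-1,2,3,3a,8,8a-hexahydroazulen-4(5H)-one
Conditions: HF·pyridine, pyridine, THF, 0 °C
Reagents that add atoms: none
Why: Buffered fluoride-mediated desilylation cleaves the triethylsilyl ether faster than the hindered secondary tert-butyldimethylsilyl ether, and the weakly acidic medium avoids both retro-aldol cleavage of the β-hydroxy ketone and return of the alkene into conjugation.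

**Step 14**
Reactants: 27 (1R,3R,3aR,8aR)-1-(tert-butyldimethylsilyloxy)-3-hydroxy-6,8a-dimethyl-3-(propan-2-yl)-1,2,3,3a,8,8a-hexahydroazulen-4(5H)-one
Product: 28 (1R,3R,3aS,4S,8aR)-1-(tert-butyldimethylsilyloxy)-6,8a-dimethyl-3-(propan-2-yl)-1,2,3,3a,4,5,8,8a-octahydroazulene-3,4-diol
Conditions: Me4NBH(OAc)3, MeCN/AcOH (1:1), −30 → −20 °C
Reagents that add atoms: none
Why: Evans–Saksena reduction in which the tertiary C7 hydroxyl binds boron and delivers hydride to the face of the C9 carbonyl on which C7 lies, so that the new C9 hydroxyl ends on the face of C8–H and C9 is set as S.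

**Step 15**
Reactants: 29 4-hydroxybenzoic acid
Product: 31 4-(tert-butyldimethylsilyloxy)benzoic acid, via bis-silyl benzoate 30 (not isolated)
Conditions: tBuMe2SiCl (2.2 equiv), imidazole, DMF, rt; then AcOH/THF/H2O, rt
Reagents that add atoms: tert-butylchlorodimethylsilane, CC(C)(C)[Si](C)(C)Cl
Why: Silylation of phenol and acid followed by selective hydrolysis of the much more labile silyl ester is the standard protection of a phenolic acid.

**Step 16**
Reactants: 28 (1R,3R,3aS,4S,8aR)-1-(tert-butyldimethylsilyloxy)-6,8a-dimethyl-3-(propan-2-yl)-1,2,3,3a,4,5,8,8a-octahydroazulene-3,4-diol; 31 4-(tert-butyldimethylsilyloxy)benzoic acid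
Product: 32 (1R,3R,3aS,4S,8aR)-1-(tert-butyldimethylsilyloxy)-3-hydroxy-6,8a-dimethyl-3-(propan-2-yl)-1,2,3,3a,4,5,8,8a-octahydroazulen-4-yl 4-(tert-butyldimethylsilyloxy)benzoate
Conditions: DCC, DMAP, CH2Cl2, rt
Reagents that add atoms: none
Why: Steglich esterification acylates the secondary C9 hydroxyl while the tertiary C7 hydroxyl is unreactive, and the C9–O bond is not broken, so its configuration is kept.

**Step 17**
Reactants: 32 (1R,3R,3aS,4S,8aR)-1-(tert-butyldimethylsilyloxy)-3-hydroxy-6,8a-dimethyl-3-(propan-2-yl)-1,2,3,3a,4,5,8,8a-octahydroazulen-4-yl 4-(tert-butyldimethylsilyloxy)benzoate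
Product: 33 (1R,3R,3aS,4S,8aR)-1,3-dihydroxy-6,8a-dimethyl-3-(propan-2-yl)-1,2,3,3a,4,5,8,8a-octahydroazulen-4-yl 4-hydroxybenzoate
Conditions: HF·pyridine, THF, rt
Reagents that add atoms: none
Why: Fluoride-mediated desilylation removes the aryl and the secondary silyl ether in one operation under weakly acidic conditions that leave the ester, the tertiary alcohol and the trisubstituted alkene untouched.

**Compound list**
1 | 2,5-dimethylfuran | Cc1ccc(C)o1 | starting material
2 | 1,3-dichloropropan-2-one | ClCC(=O)CCl | starting material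
3 | 2-chloro-1,5-dimethyl-8-oxabicyclo[3.2.1]oct-6-en-3-one (racemic, both C2 epimers, bridge necessarily cis) | CC12C=CC(C)(O1)CC(=O)C2Cl | intermediate
4 | 2-chloro-1,5-dimethyl-8-oxabicyclo[3.2.1]octan-3-one (racemic, both C2 epimers) | CC12CCC(C)(O1)CC(=O)C2Cl | intermediate (not isolated)
5 | (1R,5S)-1,5-dimethyl-8-oxabicyclo[3.2.1]octan-3-one (meso) | C[C@@]12CC[C@@](C)(O1)CC(=O)C2 | intermediate
6 | 6-hydroxy-3,6-dimethylcyclohept-2-en-1-one (racemic) | CC1=CC(=O)CC(C)(O)CC1 | intermediate (not isolated)
7 | 3,6-dimethylcyclohepta-2,6-dien-1-one | CC1=CC(=O)C=C(C)CC1 | intermediate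
8 | hex-1-yne | CCCCC#C | starting material
9 | (E)-hex-1-enyl(diisobutyl)aluminium | CCCC/C=C/[Al](CC(C)C)CC(C)C | intermediate (not isolated)
10 | (6R)-6-[(1E)-hex-1-en-1-yl]-3,6-dimethylcyclohept-2-en-1-one | CC1=CC(=O)C[C@@](C)(CC1)/C=C/CCCC | intermediate
11 | secondary ozonide (1,2,4-trioxolane) of 10, trioxolane carbons unassigned | CC1=CC(=O)C[C@@](C)(CC1)C1OOC(CCCC)O1 | intermediate (not isolated)
12 | (1R)-1,5-dimethyl-3-oxocyclohept-4-ene-1-carbaldehyde | CC1=CC(=O)C[C@@](C)(CC1)C=O | intermediate
13 | 3-methylbutan-2-one | CC(=O)C(C)C | starting material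
14 | diisopinocampheylboron enolate of 13 (3-methylbut-1-en-2-yl borinate) | C=C(C(C)C)OB([C@@H]1C[C@@H]2C[C@H]([C@H]1C)C2(C)C)[C@@H]1C[C@@H]2C[C@H]([C@H]1C)C2(C)C | intermediate (not isolated)
15 | diisopinocampheylboron aldolate of 16 | CC1=CC(=O)C[C@@](C)(CC1)[C@H](OB([C@@H]2C[C@@H]3C[C@H]([C@H]2C)C3(C)C)[C@@H]2C[C@@H]3C[C@H]([C@H]2C)C3(C)C)CC(=O)C(C)C | intermediate (not isolated)
16 | (6R)-6-[(1R)-1-hydroxy-4-methyl-3-oxopentyl]-3,6-dimethylcyclohept-2-en-1-one | CC1=CC(=O)C[C@@](C)(CC1)[C@H](O)CC(=O)C(C)C | intermediate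
17 | (6R)-6-[(1R,3R)-1,3-dihydroxy-4-methylpentyl]-3,6-dimethylcyclohept-2-en-1-one | CC1=CC(=O)C[C@@](C)(CC1)[C@H](O)C[C@@H](O)C(C)C | intermediate
18 | (6R)-6-[(1R,3R)-1-hydroxy-4-methyl-3-(triethylsilyloxy)pentyl]-3,6-dimethylcyclohept-2-en-1-one | CC1=CC(=O)C[C@@](C)(CC1)[C@H](O)C[C@@H](O[Si](CC)(CC)CC)C(C)C | intermediate
19 | (6R)-6-[(1R,3R)-1-(tert-butyldimethylsilyloxy)-4-methyl-3-(triethylsilyloxy)pentyl]-3,6-dimethylcyclohept-2-en-1-one | CC1=CC(=O)C[C@@](C)(CC1)[C@H](O[Si](C)(C)C(C)(C)C)C[C@@H](O[Si](CC)(CC)CC)C(C)C | intermediate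
20 | lithium α′-enolate of 19 | CC1=CC([O-])=C[C@@](C)(CC1)[C@H](O[Si](C)(C)C(C)(C)C)C[C@@H](O[Si](CC)(CC)CC)C(C)C.[Li+] | intermediate (not isolated)
21 | 7-(trifluoroacetyl) derivative of 19 (C7 of the ring unassigned, largely enolised) | CC1=CC(=O)C(C(=O)C(F)(F)F)[C@@](C)(CC1)[C@H](O[Si](C)(C)C(C)(C)C)C[C@@H](O[Si](CC)(CC)CC)C(C)C | intermediate (not isolated)
22 | (3R)-3-[(1R,3R)-1-(tert-butyldimethylsilyloxy)-4-methyl-3-(triethylsilyloxy)pentyl]-2-diazo-3,6-dimethylcyclohept-6-en-1-one | CC1=CC(=O)C(=[N+]=[N-])[C@@](C)(CC1)[C@H](O[Si](C)(C)C(C)(C)C)C[C@@H](O[Si](CC)(CC)CC)C(C)C | intermediate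
23 | (1R,3R,3aS,8aR)-1-(tert-butyldimethylsilyloxy)-6,8a-dimethyl-3-(propan-2-yl)-3-(triethylsilyloxy)-2,3,3a,7,8,8a-hexahydroazulen-4(1H)-one (cis-fused) | CC1=CC(=O)[C@H]2[C@@](C)(CC1)[C@H](O[Si](C)(C)C(C)(C)C)C[C@@]2(O[Si](CC)(CC)CC)C(C)C | intermediate (not isolated)
24 | (1R,3R,3aR,8aR)-1-(tert-butyldimethylsilyloxy)-6,8a-dimethyl-3-(propan-2-yl)-3-(triethylsilyloxy)-2,3,3a,7,8,8a-hexahydroazulen-4(1H)-one (trans-fused) | CC1=CC(=O)[C@@H]2[C@@](C)(CC1)[C@H](O[Si](C)(C)C(C)(C)C)C[C@@]2(O[Si](CC)(CC)CC)C(C)C | intermediate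
25 | potassium dienolate of 24 (C9–O enolate, C9=C10 and C1=C2) | CC1=CC[C@@]2(C)[C@H](O[Si](C)(C)C(C)(C)C)C[C@@](O[Si](CC)(CC)CC)(C(C)C)[C@@H]2C([O-])=C1.[K+] | intermediate (not isolated)
26 | (1R,3R,3aR,8aR)-1-(tert-butyldimethylsilyloxy)-6,8a-dimethyl-3-(propan-2-yl)-3-(triethylsilyloxy)-1,2,3,3a,8,8a-hexahydroazulen-4(5H)-one | CC1=CC[C@@]2(C)[C@H](O[Si](C)(C)C(C)(C)C)C[C@@](O[Si](CC)(CC)CC)(C(C)C)[C@@H]2C(=O)C1 | intermediate
27 | (1R,3R,3aR,8aR)-1-(tert-butyldimethylsilyloxy)-3-hydroxy-6,8a-dimethyl-3-(propan-2-yl)-1,2,3,3a,8,8a-hexahydroazulen-4(5H)-one | CC1=CC[C@@]2(C)[C@H](O[Si](C)(C)C(C)(C)C)C[C@@](O)(C(C)C)[C@@H]2C(=O)C1 | intermediate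
28 | (1R,3R,3aS,4S,8aR)-1-(tert-butyldimethylsilyloxy)-6,8a-dimethyl-3-(propan-2-yl)-1,2,3,3a,4,5,8,8a-octahydroazulene-3,4-diol | CC1=CC[C@@]2(C)[C@H](O[Si](C)(C)C(C)(C)C)C[C@@](O)(C(C)C)[C@@H]2[C@@H](O)C1 | intermediate
29 | 4-hydroxybenzoic acid | OC(=O)c1ccc(O)cc1 | starting material
30 | tert-butyldimethylsilyl 4-(tert-butyldimethylsilyloxy)benzoate | CC(C)(C)[Si](C)(C)OC(=O)c1ccc(O[Si](C)(C)C(C)(C)C)cc1 | intermediate (not isolated)
31 | 4-(tert-butyldimethylsilyloxy)benzoic acid | CC(C)(C)[Si](C)(C)Oc1ccc(cc1)C(O)=O | intermediate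
32 | (1R,3R,3aS,4S,8aR)-1-(tert-butyldimethylsilyloxy)-3-hydroxy-6,8a-dimethyl-3-(propan-2-yl)-1,2,3,3a,4,5,8,8a-octahydroazulen-4-yl 4-(tert-butyldimethylsilyloxy)benzoate | CC1=CC[C@@]2(C)[C@H](O[Si](C)(C)C(C)(C)C)C[C@@](O)(C(C)C)[C@@H]2[C@@H](OC(=O)c2ccc(O[Si](C)(C)C(C)(C)C)cc2)C1 | intermediate
33 | (1R,3R,3aS,4S,8aR)-1,3-dihydroxy-6,8a-dimethyl-3-(propan-2-yl)-1,2,3,3a,4,5,8,8a-octahydroazulen-4-yl 4-hydroxybenzoate | CC1=CC[C@@]2(C)[C@H](O)C[C@@](O)(C(C)C)[C@@H]2[C@@H](OC(=O)c2ccc(O)cc2)C1 | target

**Step count**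
Total: 17 steps. Longest linear sequence: 16 steps (steps 1–14, 16 and 17); step 15 is a one-step side branch.

**Steps most likely to fail**

1. Step 11. The base stage may not deliver the trans ring fusion: with the bulky silyloxy group on C7 the equilibrium at C8 may stay on the cis side, or the C8 enolate may expel that silyloxy group. In the insertion stage the carbenoid may also be lost to attack by the C7 ether oxygen or to a 1,2-shift from C4. The fallback changes the element that controls C8 from sterics at the silyl ether to a hydrogen bond in the free aldol. It sets out from 23, which is isolated by running the insertion without DBU. HF·pyridine (pyridine, THF, 0 °C) should remove the triethylsilyl group to give the cis-fused hydroxy enone (1R,3R,3aS,8aR)-1-(tert-butyldimethylsilyloxy)-3-hydroxy-6,8a-dimethyl-3-(propan-2-yl)-2,3,3a,7,8,8a-hexahydroazulen-4(1H)-one F1. In F1 the C7 hydroxyl and the C9 carbonyl are trans on the cyclopentane; after inversion at C8 they become cis and can form an intramolecular hydrogen bond. Hydroxide is also a poorer leaving group than silanolate. Equilibration with DBU in toluene at rt should therefore favour the trans-fused hydroxy enone (1R,3R,3aR,8aR)-1-(tert-butyldimethylsilyloxy)-3-hydroxy-6,8a-dimethyl-3-(propan-2-yl)-2,3,3a,7,8,8a-hexahydroazulen-4(1H)-one F2. Et3SiOTf and 2,6-lutidine (CH2Cl2, −78 °C) then silylate the tertiary hydroxyl, and the route is rejoined at 24.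

2. Step 12. Deprotonation may take the C8 methine or the C1 methyl group instead of C2–H2, protonation of the dienolate may occur at the γ-carbon, the C8 enolate may eliminate the silyloxy group, and the alkene may drift back into conjugation on handling. The fallback separates dienolate formation from protonation and avoids the strong amide base. It sets out from 24. Soft enolisation with Me3SiOTf and Et3N (CH2Cl2, 0 °C) should give the thermodynamically preferred linear dienol ether, the 4-(trimethylsilyloxy)-4,6-diene F3, which can be isolated and its regiochemistry checked. Bu4NF with AcOH in THF at −78 °C then releases the dienolate and protonates it at C10, and the route is rejoined at 26.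

3. Step 4. Enantioselectivity or conversion may be low when a quaternary carbon is built on a cross-conjugated dienone, and isobutyl or hydride may be transferred from aluminium instead of the alkenyl group. The fallback replaces asymmetric catalysis by resolution. It sets out from 7. CH2=CHMgBr with catalytic CuBr·SMe2 (THF, −40 °C) should give racemic 6-ethenyl-3,6-dimethylcyclohept-2-en-1-one F4 by conjugate addition. Preparative chromatography on a chiral stationary phase then gives (6R)-6-ethenyl-3,6-dimethylcyclohept-2-en-1-one F5. Ozonolysis of the vinyl group (O3, CH2Cl2, −78 °C; PPh3) through the secondary ozonide F6 gives the aldehyde, and the route is rejoined at 12.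

**Further compounds**
F1 | step 11 | (1R,3R,3aS,8aR)-1-(tert-butyldimethylsilyloxy)-3-hydroxy-6,8a-dimethyl-3-(propan-2-yl)-2,3,3a,7,8,8a-hexahydroazulen-4(1H)-one | CC1=CC(=O)[C@H]2[C@@](C)(CC1)[C@H](O[Si](C)(C)C(C)(C)C)C[C@@]2(O)C(C)C
F2 | step 11 | (1R,3R,3aR,8aR)-1-(tert-butyldimethylsilyloxy)-3-hydroxy-6,8a-dimethyl-3-(propan-2-yl)-2,3,3a,7,8,8a-hexahydroazulen-4(1H)-one | CC1=CC(=O)[C@@H]2[C@@](C)(CC1)[C@H](O[Si](C)(C)C(C)(C)C)C[C@@]2(O)C(C)C
F3 | step 12 | trimethylsilyl dienol ether of 24 (C9–OSiMe3, C9=C10 and C1=C2) | CC1=CC[C@@]2(C)[C@H](O[Si](C)(C)C(C)(C)C)C[C@@](O[Si](CC)(CC)CC)(C(C)C)[C@@H]2C(O[Si](C)(C)C)=C1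
F4 | step 4 | 6-ethenyl-3,6-dimethylcyclohept-2-en-1-one (racemic) | CC1=CC(=O)CC(C)(CC1)C=C
F5 | step 4 | (6R)-6-ethenyl-3,6-dimethylcyclohept-2-en-1-one | CC1=CC(=O)C[C@@](C)(CC1)C=C
F6 | step 4 | secondary ozonide (1,2,4-trioxolane) of F5 | CC1=CC(=O)C[C@@](C)(CC1)C1OOCO1
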